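At the last gamma reading, 15.0 h, the analysis shows 21% of target, and I ask how far that one reading carries to red and violet.

the same everywhere: starting material 0.014 M; free enzyme 0.01 mol%
- zeta: second substrate 0.58 equiv (fed, over 15 h); temperature 25 °C; run made earlier; the fed solution adds 0.20 times the starting volume
- gamma: second substrate 1.5 equiv (fed, over 15 h); temperature 40 °C; run made earlier; the fed solution adds 0.20 times the starting volume
- red: second substrate 2.00 equiv (fed, over 15 h); temperature 40 °C; the fed solution adds 0.20 times the starting volume; time 15 h
- violet: second substrate 0.660 equiv; temperature 40 °C; everything together at the start, the whole solution of second substrate included, so that from the start the volume is larger by 0.20 times the starting volume; time 25 h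

| run | time / h | target / % | starting material / % |
|---|---|---|---|
| zeta | 3.00 | 0 | 101 |
| zeta | 4.00 | 2 | 99 |
| zeta | 6.00 | 4 | 103 |
| zeta | 10.0 | 4 | 95 |
| zeta | 20.0 | 11 | 86 |
| zeta | 30.0 | 12 | 85 |
| gamma | 2.50 | 0 | 100 |
| gamma | 5.00 | 1 | 97 |
| gamma | 8.00 | 7 | 95 |
| gamma | 10.0 | 12 | 91 |
| gamma | 12.0 | 13 | 87 |
| gamma | 15.0 | 21 | 78 |

(scatter of a reading: 2 percentage points)

* which one finishes higher in amount of target, in percent of the starting material charged ("neither" within 2 percentage points) (red / violet / neither)
* amount of target at the end, in percent of the starting material charged, red
* amount of target at the end, in percent of the starting material charged, violet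

- charges are per starting volume, the dose included; the dosed solution carries all of it
- the analysis behind the earlier runs scatters by 2 percentage points, standard deviation
- a reading or a percentage of target counts all its forms, free or not

I replace the rising curve by its mean: target made = a yield per hour and per equivalent × hours × mean free second substrate. Which inputs must be known well? Temperature and loading need no correction, since gamma, red and violet share 40 °C and 0.01 mol%. A scatter of 2 percentage points on that 21% moves the yield, but it moves red and violet in the same direction.

The mean needs care too. If target rises as the square of time in a fed flask, the steady feed offers half its charge, less a third of the target made; if target rises steadily in a batch, that flask offers its whole charge, less half of the target made. Volume matters too: violet's dilution against the mean of a fed flask puts a factor 0.917 on its yield. Zeta is the risk, reading 11% and 12% late on, with 0.58 equiv at 25 °C; gamma, with 1.5 equiv at 40 °C, is still rising at its last reading, so I carry no stop over, though gamma shows nothing past 15.0 h and violet runs to 25 h.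

Mean-exposure yield, from gamma: 0.0206 /h per equivalent

Red: 28.0%

Violet: 25.2%

So I put red ahead by 2.8 points, narrowly past the margin of 2 points.

The forecast says red, with 24% for red and 14% for violet, reading zeta thus: “This looks like an equilibrium ceiling”.

The flask gives 24.9% for red and 25.2% for violet: neither.

    ternary complex → free enzyme + target (k = 1800 /h, Ea = 72.0 kJ/mol)
    2 ternary complex → spent catalyst (k = 7.50 × 10⁵ /M/h, Ea = 46.0 kJ/mol)
    starting material + free enzyme ⇌ starting complex (K = 210 /M, k = 8.60 × 10⁶ /M/h, Ea = 44.0 kJ/mol, ΔH = −1.00 kJ/mol)
    second substrate + free enzyme + target → free enzyme + over-reaction product (k = 1.40 × 10⁶ /M²/h, Ea = 39.0 kJ/mol)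
    free enzyme → unfolded enzyme (k = 2.80 × 10⁻⁴ /h, Ea = 262 kJ/mol)
    crystals ⇌ target, rate k6*(cs6 - [target]) while solid is left; crystals form when [target] > cs6 (solubility = 7.60 mM, k = 0.680 /h)
    second substrate + starting complex ⇌ ternary complex (K = 19.0 /M, k = 2.70 × 10⁵ /M/h, Ea = 41.0 kJ/mol, ΔH = −47.0 kJ/mol)
    (constants at 40 °C)

Violet meets my figure, with 59.2% of its second substrate still there; red stands 3.1 points below mine, with 29.2% spent catalyst against violet's 15.3%. In red, the forward step of second substrate onto starting complex, taken alone, gives second substrate a half-life of 5.9 h at 15.0 h, longer than the 0.28 h that the forward binding alone gives starting material at 9.37 h, and at 7.50 h starting complex, the resting state at that moment, holds 57.1% of the catalyst against 11.2% ternary complex.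

For a neighbour of red charged with 0.04 mol% of free enzyme, all else as in red, I scale the yield by the loading, and the rule gives 87.5%. That neighbour gives 56.6%, with 8.05% over-reaction product and 44.2% spent catalyst.

The runs are calculated on assumed constants, and the scatter is random.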